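Readings and results are calculated from invented constants; noise was put on by code.

Read the early times first: north, charged with c(free catalyst) 0.30 mM against c(impurity) 0.39 mM, stands near 2.3 % of target after 1.00 h and stays there.

| flask | starting material | reagent | free catalyst | impurity | remark | time |
|---|---|---|---|---|---|---|
| south | 0.010 M | 0.011 M | 0.61 mM | 0.39 mM | run made earlier |  |
| north | 0.010 M | 0.011 M | 0.30 mM | 0.39 mM | run made earlier |  |
| south-east | 0.010 M | 0.011 M | 1.2 mM | 0.39 mM | run made earlier |  |
| alder | 0.010 M | 0.0110 M | 0.61 mM | 0.39 mM | everything together at the start | 8.0 h |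
| birch | 0.010 M | 0.0110 M (fed, over 5.0 h) | 0.61 mM | 0.39 mM | all else is in the flask from the start; the feed brings no volume worth counting | 8.0 h |
| oak | 0.010 M (fed, over 5.0 h) | 0.0110 M | 0.61 mM | 0.39 mM | all else is in the flask from the start; the feed brings no volume worth counting | 8.0 h |

| run | time / h | target / % | starting material / % |
|---|---|---|---|
| south | 0.333 | 5.8 | 93.3 |
| south | 1.00 | 15.4 | 84.5 |
| south | 1.50 | 21.6 | 77.2 |
| south | 2.50 | 33.8 | 64.6 |
| south | 4.00 | 49.6 | 49.1 |
| south | 5.00 | 59.2 | 41.1 |
| north | 1.00 | 2.3 | 96.9 |
| north | 2.00 | 2.7 | 97.9 |
| north | 3.00 | 1.7 | 98.5 |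
| north | 4.00 | 2.3 | 97.3 |
| north | 5.00 | 2.3 | 96.9 |
| north | 6.00 | 2.5 | 98.4 |
| south-east | 0.500 | 23.7 | 73.1 |
| south-east | 0.833 | 37.6 | 58.9 |
| south-east | 1.33 | 55.9 | 42.4 |
| south-east | 2.50 | 85.1 | 13.5 |
| south-east | 4.00 | 98.6 | 0.6 |
| south-east | 6.00 | 100.5 | 0.5 |

(readings scatter by 0.5 percentage points)

* the flask with the highest amount of target, in percent of the starting material charged ("all alike" if they lie within 1.5 percentage points) (alder / birch / oak / all alike)
* final target, as a percentage of the starting material charged, in alder
* final target, as a percentage of the starting material charged, in birch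
* final target, as a percentage of the starting material charged, in oak



Take the impurity as removing catalyst one for one, and carry what remains: 0.220 mM in south, 0.810 mM in south-east. This is the surplus catalyst, charged free catalyst minus charged impurity. Now go to logarithms. The first-order constant read for starting material is 0.178 h⁻¹ in south and 0.627 h⁻¹ early in south-east, a rise of 0.547 in log10. Charged catalyst rises by 0.294, the surplus by 0.566. So read the rate as following the surplus to the first power.

Then rank the numbers. Subtraction magnifies a relative error by charge over surplus:

| Number | Gain on the constant | Target moved in alder per percent of error |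
|---|---|---|
| c(free catalyst) | 2.77 | 0.95 percentage points |
| c(impurity) | 1.77 | 0.61 points |
| time | 1 | 0.34 points |

Starting material and reagent never varied in these runs, so leave them unranked. Both catalyst charges must be known well. Alder repeats the south charges, so I reckon 75.9 % of target there at 8.0 h.

The forecast, a little above my figure, gives 78 % in alder, 94 % in birch and 66 % in oak, so birch leads: “I favour reagent held off-cycle on the catalyst”.

The flasks give 80.5 % in alder, 65.1 % in birch and 78.3 % in oak, so alder leads.

    starting material + catalyst intermediate A → catalyst intermediate B (k = 65400 M⁻¹ h⁻¹)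
    reagent + free catalyst → catalyst intermediate A (k = 1250 M⁻¹ h⁻¹)
    catalyst intermediate C → free catalyst + target (k = 14.1 h⁻¹)
    catalyst intermediate B ⇌ released group + catalyst intermediate C (K = 0.0230 M, k = 689 h⁻¹)
    free catalyst + impurity → spent catalyst (k = 81200 M⁻¹ h⁻¹)

Alder holds 63.9 % of its catalyst as spent catalyst at 8.00 h, the share 63.9 % that the charges give, which leaves the surplus of 0.220 mM. Remove the step of free catalyst with impurity and the gap between alder and birch falls from 15 points to 0.0055 points: the largest single effect on that gap, though this does not make it the main reason. A neighbour of alder charged with 0.240 mM of free catalyst has a surplus of −0.150 mM: its spent catalyst stands at 100 %, its impurity left at 38.5 %, and its target at 1.61 %.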